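**Retrosynthetic overview**

1. The target is unmasked from the bis-silyl ether 30, which comes from acylation of the C8 hydroxyl of macrocyclic alcohol 25 with the (S)-acid 29.
2. The ten-membered carbocycle of 25 is closed at C8–C9 by an intramolecular allylboration with allylic transposition of aldehyde 23 (released from acetal 22). This one event should form the ring, the cis C1=C10 alkene and the C8 carbinol centre.
3. The enabling feature is the homoallylic alcohol array O–C8H–C9H2–C10(CH3)=C1H inside the ten-membered ring: the carbinol carbon C8 lies next to the allylic CH2 (C9) of the cis trisubstituted alkene. The trans C4=C5 alkene and the trans-fused γ-lactone (C6, C7, C11, C12, O) act as stiff spacers between C1 and C8.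
4. Boronate 22 comes from allylic carbonate 21 by copper-catalysed SN2' borylation. The lactone comes from an Evans syn-aldol/lactonisation of succinyl imide 12 with enal 9, followed by α-methylation.
5. Enal 9 comes from syn-carbocupration of ynoate 5 with the Grignard reagent of bromide 3. Ring order: γ-lactone first (step 8), ten-membered carbocycle second (step 16).

Key step: step 16

Remark (numbering): ring carbons are numbered as in germacranes. C10 carries the methyl group, C4 the CH2OH group (C15), C6 the lactone oxygen, C7 the lactone ring fusion, C8 the acyloxy group, and C9 is the ring CH2 between C8 and C10. C11 is the lactone CH(CH3) and C12 the lactone C=O. The target is 6R,7R,8S,11S with a 3S side chain; C9 and C2 are cis on C1=C10, and C3 and C6 are trans on C4=C5.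

Remark (abbreviations): TBS = tert-butyldimethylsilyl, TBDPS = tert-butyldiphenylsilyl, pin = pinacolato. "Chain A" = (1Z,5E)-7-(TBS-oxy)-2-(TBDPS-oxymethyl)-6-methylhepta-1,5-dien-1-yl.

Remark (assumptions): compounds 1, 4, 10, 11 and 26 are taken as purchasable. The sense of induction of the chiral copper catalyst in step 15 is assumed; the antipodal ligand would be used if the opposite sense were found.

**Route**

Step 1
Reactants: 1 5-bromo-2-methylpent-2-ene
Product: 2 (E)-5-bromo-2-methylpent-2-en-1-ol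
Conditions: SeO2 (cat.), tBuOOH, CH2Cl2, 0 °C to rt
Reagents that add atoms: tert-butyl hydroperoxide CC(C)(C)OO
Why: Allylic oxidation with SeO2 (ene reaction, then [2,3]-sigmatropic shift) attacks the E-methyl group of a trisubstituted alkene, so the E-allylic alcohol should form with the primary bromide untouched.

Step 2
Reactants: 2 (E)-5-bromo-2-methylpent-2-en-1-ol
Product: 3 (E)-[(5-bromo-2-methylpent-2-en-1-yl)oxy](tert-butyl)dimethylsilane
Conditions: TBSCl, imidazole, CH2Cl2, rt
Reagents that add atoms: tert-butyldimethylsilyl chloride CC(C)(C)[Si](C)(C)Cl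
Why: Standard silylation of a primary alcohol; this acid-labile ether is meant to fall off later in step 13.

Step 3
Reactants: 4 methyl 4-hydroxybut-2-ynoate
Product: 5 methyl 4-[(tert-butyldiphenylsilyl)oxy]but-2-ynoate
Conditions: TBDPSCl, imidazole, CH2Cl2, 0 °C to rt
Reagents that add atoms: tert-butyldiphenylsilyl chloride CC(C)(C)[Si](Cl)(c1ccccc1)c1ccccc1
Why: Standard silylation; the robust TBDPS group protects the future C15 oxygen to the end of the route.

Step 4
Reactants: 3 (E)-[(5-bromo-2-methylpent-2-en-1-yl)oxy](tert-butyl)dimethylsilane; 5 methyl 4-[(tert-butyldiphenylsilyl)oxy]but-2-ynoate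
Product: 7 methyl (2Z,6E)-8-(TBS-oxy)-3-(TBDPS-oxymethyl)-7-methylocta-2,6-dienoate, via Grignard reagent 6 (not isolated)
Conditions: Mg, THF, 40 °C; CuBr·SMe2 (1 equiv), THF, −78 °C; then 5, −78 °C; NH4Cl (aq.), −78 °C
Reagents that add atoms: none
Why: Syn-carbocupration of a 2-ynoate (conjugate addition of an organocopper reagent) puts the new alkyl group and the hydrogen cis at −78 °C, which fixes the C4=C5 geometry of the target with the silyloxymethyl group cis to the ester carbon (the future C6).

Step 5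
Reactants: 7 methyl (2Z,6E)-8-(TBS-oxy)-3-(TBDPS-oxymethyl)-7-methylocta-2,6-dienoate
Product: 8 (2Z,6E)-8-(TBS-oxy)-3-(TBDPS-oxymethyl)-7-methylocta-2,6-dien-1-ol
Conditions: iBu2AlH (2.5 equiv), CH2Cl2, −78 °C; potassium sodium tartrate (aq.)
Reagents that add atoms: none
Why: 1,2-Reduction of the enoate by the aluminium hydride leaves both alkenes and both silyl ethers untouched.

Step 6
Reactants: 8 (2Z,6E)-8-(TBS-oxy)-3-(TBDPS-oxymethyl)-7-methylocta-2,6-dien-1-ol
Product: 9 (2Z,6E)-8-(TBS-oxy)-3-(TBDPS-oxymethyl)-7-methylocta-2,6-dienal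
Conditions: Dess–Martin periodinane, CH2Cl2, 0 °C to rt
Reagents that add atoms: none
Why: Dess–Martin oxidation of the allylic alcohol is mild and should not isomerise the 2Z enal.

Step 7
Reactants: 10 (S)-4-benzyloxazolidin-2-one; 11 methyl 4-chloro-4-oxobutanoate
Product: 12 methyl 4-[(4S)-4-benzyl-2-oxooxazolidin-3-yl]-4-oxobutanoate
Conditions: nBuLi, THF, −78 °C; then 11, −78 °C to 0 °C
Reagents that add atoms: none
Why: N-Acylation of the lithiated oxazolidinone by the acid chloride, which is far more reactive than the methyl ester.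

Step 8
Reactants: 12 methyl 4-[(4S)-4-benzyl-2-oxooxazolidin-3-yl]-4-oxobutanoate; 9 (2Z,6E)-8-(TBS-oxy)-3-(TBDPS-oxymethyl)-7-methylocta-2,6-dienal
Product: 14 (4S)-4-benzyl-3-{[2,3-trans-2-(chain A)-5-oxotetrahydrofuran-3-yl]carbonyl}oxazolidin-2-one with C6 and C7 as in the target, via syn-aldol adduct 13 (not isolated)
Conditions: Bu2BOTf, iPr2NEt, CH2Cl2, −78 °C to 0 °C; then 9, −78 °C to 0 °C; pH 7 buffer, MeOH, H2O2
Reagents that add atoms: none
Why: The Evans syn-aldol reaction of the Z-boron enolate (chair Zimmerman–Traxler transition state, aldehyde anti to the benzyl group) sets C6 and C7, and the aldol oxygen then closes the γ-lactone on the methyl ester to give the 4,5-trans lactone, as known for succinyl imides.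

Step 9
Reactants: 14 trans-lactone imide
Product: 15 2,3-trans-2-(chain A)-5-oxotetrahydrofuran-3-carboxylic acid (C6 and C7 as in the target)
Conditions: LiOH, H2O2, THF/H2O, 0 °C; Na2SO3 (aq.); HCl (aq.) to pH 3
Reagents that add atoms: hydrogen peroxide OO
Why: Lithium hydroperoxide attacks the exocyclic imide carbonyl selectively, so the auxiliary is released and the lactone is kept (or re-closes on acidification).

Step 10
Reactants: 15 lactone acid
Product: 16 all-trans 2-(chain A)-4-methyl-5-oxotetrahydrofuran-3-carboxylic acid (C6, C7 and C11 as in the target)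
Conditions: NaN(SiMe3)2 (2.2 equiv), THF, −78 °C; MeI; HCl (aq.)
Reagents that add atoms: iodomethane CI
Why: The lactone enolate of the carboxylate is methylated on the face anti to the neighbouring C7 carboxylate (enolate alkylation), which sets C11 trans to C7.

Step 11
Reactants: 16 methylated lactone acid
Product: 18 all-trans 5-(chain A)-4-(hydroxymethyl)-3-methyldihydrofuran-2(3H)-one, via mixed anhydride 17 (not isolated)
Conditions: iBuOCOCl, N-methylmorpholine, THF, −15 °C; then NaBH4, H2O, 0 °C
Reagents that add atoms: none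
Why: The mixed carbonic anhydride is much more electrophilic than the lactone, so NaBH4 reduces only the activated carboxyl group; borane is avoided because of the alkenes.

Step 12
Reactants: 18 hydroxymethyl lactone
Product: 19 all-trans 2-(chain A)-4-methyl-5-oxotetrahydrofuran-3-carbaldehyde (the C8 aldehyde)
Conditions: Dess–Martin periodinane, CH2Cl2, 0 °C to rt
Reagents that add atoms: none
Why: Mild alcohol oxidation; C7 next to the aldehyde already sits in the thermodynamically preferred all-trans arrangement, so epimerisation is not expected to matter.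

Step 13
Reactants: 19 lactone aldehyde
Product: 20 all-trans 4-(dimethoxymethyl)-5-[(1Z,5E)-7-hydroxy-2-(TBDPS-oxymethyl)-6-methylhepta-1,5-dien-1-yl]-3-methyldihydrofuran-2(3H)-one
Conditions: HC(OMe)3, camphor-10-sulfonic acid (5 mol %), MeOH, 0 °C to rt
Reagents that add atoms: trimethyl orthoformate COC(OC)OC
Why: Acid-catalysed acetalisation masks the C8 aldehyde, and the same methanolic acid cleaves the primary TBS ether at C9 while the more acid-stable TBDPS ether survives.

Step 14
Reactants: 20 acetal with free C9 alcohol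
Product: 21 the methyl carbonate of 20 at the C9 oxygen
Conditions: ClCO2Me, pyridine, CH2Cl2, 0 °C
Reagents that add atoms: methyl chloroformate COC(Cl)=O
Why: Acylation of the only free hydroxyl group gives the leaving group needed for the copper step.

Step 15
Reactants: 21 allylic methyl carbonate
Product: 22 all-trans 4-(dimethoxymethyl)-5-[(1Z,5S)-5-(pinacolatoboryl)-2-(TBDPS-oxymethyl)-6-methylhepta-1,6-dien-1-yl]-3-methyldihydrofuran-2(3H)-one (boron on C1, S; C10=C9 now a terminal isopropenyl alkene)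
Conditions: B2pin2, CuCl (5 mol %), KOtBu (10 mol %), (R,R)-QuinoxP* (6 mol %), THF, 0 °C to rt
Reagents that add atoms: bis(pinacolato)diboron CC1(C)OB(OC1(C)C)B1OC(C)(C)C(C)(C)O1
Why: Copper-catalysed γ-selective (SN2') borylation of an allylic carbonate puts boron on C1 and moves the alkene to C10=C9; the chiral ligand should control the face of attack and set C1 (S), and the primary carbonate with an unhindered γ-carbon should react well before the allylic lactone at C6.

Step 16
Reactants: 22 allylboronate acetal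
Product: 25 8α-hydroxy-15-(TBDPS-oxy)-11βH,13-dihydrogermacra-1(10),4-dien-6α,12-olide (6R,7R,8S,11S; C9/C2 cis on C1=C10; C3/C6 trans on C4=C5), via aldehyde 23 (not isolated), via cyclic borate ester 24 (not isolated)
Conditions: pyridinium p-toluenesulfonate (0.3 equiv), THF/H2O (10:1), 0.002 M, 50 to 60 °C; NaHCO3 (aq.)
Reagents that add atoms: water O
Why: Proposed new method: slow hydrolysis of the acetal releases aldehyde 23 at high dilution, its carbonyl oxygen binds the boron atom, and the CH2 terminus of the allylboronate (C9) adds to the aldehyde carbon (C8) through a six-membered chair transition state with allylic transposition, so that boron leaves C1 and the C1=C10 double bond forms (intramolecular allylboration, SE2'). The closest known reaction types are the intermolecular allylboration of aldehydes with α-substituted pinacol allylboronates, which gives Z-homoallylic alcohols with 1,3-chirality transfer, and intramolecular allylborations that close five- and six-membered rings. The ten-membered carbocycle closes in a 10-exo-trig mode at the aldehyde, with the boron–oxygen pair bridging C1 and C8 in the transition state (a bicyclo[6.2.2] array). C8 is set by chirality transfer from C1: with the C2 chain axial on C1 (favoured by A1,2 strain with the C10 methyl group and by the pinacol ester) and C7 equatorial on C8, the (1S)-boronate should give the (8S)-alcohol. The step needs the cis over the trans C1=C10 alkene and ring closure over dimerisation; the axial C2 chain lets the six-atom tether span the chair, the trans C4=C5 alkene and the trans-fused lactone stiffen this tether, and the low stationary concentration of 23 suppresses intermolecular allylboration. The borate ester 24 is hydrolysed on work-up.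

Step 17
Reactants: 26 (R)-3-bromo-2-methylpropan-1-ol
Product: 27 (R)-(3-bromo-2-methylpropoxy)(tert-butyl)dimethylsilane
Conditions: TBSCl, imidazole, CH2Cl2, rt
Reagents that add atoms: tert-butyldimethylsilyl chloride CC(C)(C)[Si](C)(C)Cl
Why: Standard silylation of the primary alcohol; the stereocentre is not touched.

Step 18
Reactants: 27 (R)-(3-bromo-2-methylpropoxy)(tert-butyl)dimethylsilane
Product: 29 (S)-4-(TBS-oxy)-3-methylbutanoic acid, via Grignard reagent 28 (not isolated)
Conditions: Mg, THF, 40 °C; CO2 (g), −20 °C; HCl (aq.), 0 °C, to pH 3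
Reagents that add atoms: carbon dioxide O=C=O
Why: Carboxylation of the Grignard reagent adds the missing carbon; the stereocentre is β to the reacting carbon and stays as it is (the descriptor changes from R to S only by priority).

Step 19
Reactants: 25 macrocyclic alcohol; 29 (S)-4-(TBS-oxy)-3-methylbutanoic acid
Product: 30 8α-[(3S)-4-(TBS-oxy)-3-methylbutanoyloxy]-15-(TBDPS-oxy)-11βH,13-dihydrogermacra-1(10),4-dien-6α,12-olide
Conditions: 2,4,6-trichlorobenzoyl chloride, Et3N, THF, rt; then 25, DMAP, toluene, rt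
Reagents that add atoms: none
Why: Yamaguchi esterification acylates the hindered secondary alcohol through the mixed anhydride with retention at C8.

Step 20
Reactants: 30 bis-silyl ether
Product: 31 CNP0160815.1, 8α-[(3S)-4-hydroxy-3-methylbutanoyloxy]-15-hydroxy-11βH,13-dihydrogermacra-1(10),4-dien-6α,12-olide
Conditions: HF·pyridine, pyridine, THF, 0 °C to rt
Reagents that add atoms: none
Why: Buffered fluoride desilylation removes both silyl ethers under weakly acidic conditions, which should avoid lactonisation of the freed 4-hydroxybutanoate and acyl migration.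

**Compound list**

1 | 5-bromo-2-methylpent-2-ene | CC(C)=CCCBr | starting material
2 | (E)-5-bromo-2-methylpent-2-en-1-ol | OC/C(C)=C/CCBr | intermediate
3 | (E)-[(5-bromo-2-methylpent-2-en-1-yl)oxy](tert-butyl)dimethylsilane | CC(C)(C)[Si](C)(C)OC/C(C)=C/CCBr | intermediate
4 | methyl 4-hydroxybut-2-ynoate | COC(=O)C#CCO | starting material
5 | methyl 4-[(tert-butyldiphenylsilyl)oxy]but-2-ynoate | COC(=O)C#CCO[Si](c1ccccc1)(c1ccccc1)C(C)(C)C | intermediate
6 | (E)-[5-(TBS-oxy)-4-methylpent-3-en-1-yl]magnesium bromide | CC(C)(C)[Si](C)(C)OC/C(C)=C/CC[Mg]Br | intermediate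
7 | methyl (2Z,6E)-8-(TBS-oxy)-3-(TBDPS-oxymethyl)-7-methylocta-2,6-dienoate | COC(=O)/C=C(/CC/C=C(\C)CO[Si](C)(C)C(C)(C)C)CO[Si](c1ccccc1)(c1ccccc1)C(C)(C)C | intermediate
8 | (2Z,6E)-8-(TBS-oxy)-3-(TBDPS-oxymethyl)-7-methylocta-2,6-dien-1-ol | OC/C=C(/CC/C=C(\C)CO[Si](C)(C)C(C)(C)C)CO[Si](c1ccccc1)(c1ccccc1)C(C)(C)C | intermediate
9 | (2Z,6E)-8-(TBS-oxy)-3-(TBDPS-oxymethyl)-7-methylocta-2,6-dienal | O=C/C=C(/CC/C=C(\C)CO[Si](C)(C)C(C)(C)C)CO[Si](c1ccccc1)(c1ccccc1)C(C)(C)C | intermediate
10 | (S)-4-benzyloxazolidin-2-one | O=C1N[C@@H](Cc2ccccc2)CO1 | starting material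
11 | methyl 4-chloro-4-oxobutanoate | COC(=O)CCC(Cl)=O | starting material
12 | methyl 4-[(4S)-4-benzyl-2-oxooxazolidin-3-yl]-4-oxobutanoate | COC(=O)CCC(=O)N1[C@@H](Cc2ccccc2)COC1=O | intermediate
13 | open-chain syn-aldol adduct of 12 and 9 (hydroxy methyl ester; C6 and C7 as in the target) | CC(C)(C)[Si](C)(C)OC/C(C)=C/CC/C(CO[Si](c1ccccc1)(c1ccccc1)C(C)(C)C)=C/[C@@H](O)[C@H](CC(=O)OC)C(=O)N3[C@@H](Cc4ccccc4)COC3=O | intermediate
14 | (4S)-4-benzyl-3-{[2,3-trans-2-(chain A)-5-oxotetrahydrofuran-3-yl]carbonyl}oxazolidin-2-one | CC(C)(C)[Si](C)(C)OC/C(C)=C/CC/C(CO[Si](c1ccccc1)(c1ccccc1)C(C)(C)C)=C/[C@H]2OC(=O)C[C@@H]2C(=O)N3[C@@H](Cc4ccccc4)COC3=O | intermediate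
15 | 2,3-trans-2-(chain A)-5-oxotetrahydrofuran-3-carboxylic acid | CC(C)(C)[Si](C)(C)OC/C(C)=C/CC/C(CO[Si](c1ccccc1)(c1ccccc1)C(C)(C)C)=C/[C@H]2OC(=O)C[C@@H]2C(=O)O | intermediate
16 | all-trans 2-(chain A)-4-methyl-5-oxotetrahydrofuran-3-carboxylic acid | CC(C)(C)[Si](C)(C)OC/C(C)=C/CC/C(CO[Si](c1ccccc1)(c1ccccc1)C(C)(C)C)=C/[C@H]2OC(=O)[C@@H](C)[C@@H]2C(=O)O | intermediate
17 | isobutyl carbonic mixed anhydride of 16 | CC(C)(C)[Si](C)(C)OC/C(C)=C/CC/C(CO[Si](c1ccccc1)(c1ccccc1)C(C)(C)C)=C/[C@H]2OC(=O)[C@@H](C)[C@@H]2C(=O)OC(=O)OCC(C)C | intermediate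
18 | all-trans 5-(chain A)-4-(hydroxymethyl)-3-methyldihydrofuran-2(3H)-one | CC(C)(C)[Si](C)(C)OC/C(C)=C/CC/C(CO[Si](c1ccccc1)(c1ccccc1)C(C)(C)C)=C/[C@H]2OC(=O)[C@@H](C)[C@@H]2CO | intermediate
19 | all-trans 2-(chain A)-4-methyl-5-oxotetrahydrofuran-3-carbaldehyde | CC(C)(C)[Si](C)(C)OC/C(C)=C/CC/C(CO[Si](c1ccccc1)(c1ccccc1)C(C)(C)C)=C/[C@H]2OC(=O)[C@@H](C)[C@@H]2C=O | intermediate
20 | all-trans 4-(dimethoxymethyl)-5-[(1Z,5E)-7-hydroxy-2-(TBDPS-oxymethyl)-6-methylhepta-1,5-dien-1-yl]-3-methyldihydrofuran-2(3H)-one | OC/C(C)=C/CC/C(CO[Si](c1ccccc1)(c1ccccc1)C(C)(C)C)=C/[C@H]2OC(=O)[C@@H](C)[C@@H]2C(OC)OC | intermediate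
21 | methyl carbonate of 20 at the C9 oxygen | COC(=O)OC/C(C)=C/CC/C(CO[Si](c1ccccc1)(c1ccccc1)C(C)(C)C)=C/[C@H]2OC(=O)[C@@H](C)[C@@H]2C(OC)OC | intermediate
22 | all-trans 4-(dimethoxymethyl)-5-[(1Z,5S)-5-(pinacolatoboryl)-2-(TBDPS-oxymethyl)-6-methylhepta-1,6-dien-1-yl]-3-methyldihydrofuran-2(3H)-one | C=C(C)[C@@H](B1OC(C)(C)C(C)(C)O1)CC/C(CO[Si](c1ccccc1)(c1ccccc1)C(C)(C)C)=C/[C@H]2OC(=O)[C@@H](C)[C@@H]2C(OC)OC | intermediate
23 | C8 aldehyde corresponding to 22 | C=C(C)[C@@H](B1OC(C)(C)C(C)(C)O1)CC/C(CO[Si](c1ccccc1)(c1ccccc1)C(C)(C)C)=C/[C@H]2OC(=O)[C@@H](C)[C@@H]2C=O | intermediate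
24 | pinacol borate ester of 25 at the C8 oxygen | C/C1=C/CC/C(CO[Si](c3ccccc3)(c3ccccc3)C(C)(C)C)=C/[C@H]2OC(=O)[C@@H](C)[C@@H]2[C@@H](OB3OC(C)(C)C(C)(C)O3)C1 | intermediate
25 | 8α-hydroxy-15-(TBDPS-oxy)-11βH,13-dihydrogermacra-1(10),4-dien-6α,12-olide (6R,7R,8S,11S) | C/C1=C/CC/C(CO[Si](c3ccccc3)(c3ccccc3)C(C)(C)C)=C/[C@H]2OC(=O)[C@@H](C)[C@@H]2[C@@H](O)C1 | intermediate
26 | (R)-3-bromo-2-methylpropan-1-ol | BrC[C@H](C)CO | starting material
27 | (R)-(3-bromo-2-methylpropoxy)(tert-butyl)dimethylsilane | BrC[C@H](C)CO[Si](C)(C)C(C)(C)C | intermediate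
28 | (R)-[3-(TBS-oxy)-2-methylpropyl]magnesium bromide | Br[Mg]C[C@H](C)CO[Si](C)(C)C(C)(C)C | intermediate
29 | (S)-4-(TBS-oxy)-3-methylbutanoic acid | OC(=O)C[C@H](C)CO[Si](C)(C)C(C)(C)C | intermediate
30 | 8α-[(3S)-4-(TBS-oxy)-3-methylbutanoyloxy]-15-(TBDPS-oxy)-11βH,13-dihydrogermacra-1(10),4-dien-6α,12-olide | C/C1=C/CC/C(CO[Si](c3ccccc3)(c3ccccc3)C(C)(C)C)=C/[C@H]2OC(=O)[C@@H](C)[C@@H]2[C@@H](OC(=O)C[C@H](C)CO[Si](C)(C)C(C)(C)C)C1 | intermediate
31 | CNP0160815.1 | C/C1=C/CC/C(CO)=C/[C@H]2OC(=O)[C@@H](C)[C@@H]2[C@@H](OC(=O)C[C@H](C)CO)C1 | target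

**Step count and risks**

Total step count: 20 steps. Longest linear sequence: 16 steps (steps 1, 2, 4, 5, 6, 8 to 16, 19, 20).

Steps most likely to fail:

1. Step 16 (key step, proposed new method). Intermolecular allylboration may outrun the medium-ring closure, or closure may go through a chair with the C2 chain equatorial and give the trans C1=C10 alkene. The fallback uses known chemistry and closes the ring at the C1=C10 alkene instead. It sets out from aldehyde 19: reagent-controlled addition of B-methallyldiisopinocampheylborane (the antipode that gives the 8S alcohol; Et2O, −78 °C; ethanolamine work-up) should give homoallylic alcohol F1. Ring-closing metathesis of F1 with the second-generation Hoveyda–Grubbs catalyst (toluene, 80 °C, 0.001 M) joins the new 1,1-disubstituted alkene to the trisubstituted C1 alkene with loss of the silylated 2-methylallyl alcohol; the ring size should favour the cis alkene. This closure to a trisubstituted alkene in a ten-membered ring is itself demanding. The fallback comes back to the route at 25.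

2. Step 15. Facial selectivity at C1 may be poor, because the catalyst must override the remote stereocentres on a trisubstituted alkene. The fallback makes the end game stereoconvergent. It sets out from 21: the borylation mixture of 22 and its C1 epimer F2 is not separated and is put through the conditions of step 16. F2 should pass through aldehyde F3 and borate ester F4 to the 8R alcohol F5 with the same cis C1=C10 alkene, and F5 is separated from 25 by chromatography. F5 is then esterified with acid 29 under Mitsunobu conditions (PPh3, diisopropyl azodicarboxylate, toluene, 0 °C to rt) with inversion at C8. The fallback comes back to the route at 30.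

3. Step 4. The alkenylcopper intermediate may equilibrate through the allenoate and erode the C4=C5 geometry, or add a second time. The fallback locks the geometry in a ring. It sets out from bromide 3: zinc insertion (Zn, LiCl, THF, 40 °C) gives alkylzinc bromide F6, and Negishi coupling with 4-bromofuran-2(5H)-one (Pd(PPh3)4, THF, rt) gives butenolide F7. Opening with AlMe3 and N,O-dimethylhydroxylamine hydrochloride (CH2Cl2, 0 °C) gives hydroxy Weinreb amide F8; silylation (TBDPSCl, imidazole) gives F9; and reduction with iBu2AlH (THF, −78 °C) gives the aldehyde. The fallback comes back to the route at 9.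

Further compounds
F1 | step 16 | all-trans 5-(chain A)-4-[(1S)-1-hydroxy-3-methylbut-3-en-1-yl]-3-methyldihydrofuran-2(3H)-one | CC(C)(C)[Si](C)(C)OC/C(C)=C/CC/C(CO[Si](c1ccccc1)(c1ccccc1)C(C)(C)C)=C/[C@H]2OC(=O)[C@@H](C)[C@@H]2[C@@H](O)CC(C)=C
F2 | step 15 | C1 epimer of 22 (boron on C1, R) | C=C(C)[C@H](B1OC(C)(C)C(C)(C)O1)CC/C(CO[Si](c1ccccc1)(c1ccccc1)C(C)(C)C)=C/[C@H]2OC(=O)[C@@H](C)[C@@H]2C(OC)OC
F3 | step 15 | C8 aldehyde corresponding to F2 | C=C(C)[C@H](B1OC(C)(C)C(C)(C)O1)CC/C(CO[Si](c1ccccc1)(c1ccccc1)C(C)(C)C)=C/[C@H]2OC(=O)[C@@H](C)[C@@H]2C=O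
F4 | step 15 | pinacol borate ester of F5 at the C8 oxygen | C/C1=C/CC/C(CO[Si](c3ccccc3)(c3ccccc3)C(C)(C)C)=C/[C@H]2OC(=O)[C@@H](C)[C@@H]2[C@H](OB3OC(C)(C)C(C)(C)O3)C1
F5 | step 15 | 8β-hydroxy epimer of 25 (8R) | C/C1=C/CC/C(CO[Si](c3ccccc3)(c3ccccc3)C(C)(C)C)=C/[C@H]2OC(=O)[C@@H](C)[C@@H]2[C@H](O)C1
F6 | step 4 | (E)-[5-(TBS-oxy)-4-methylpent-3-en-1-yl]zinc bromide | CC(C)(C)[Si](C)(C)OC/C(C)=C/CC[Zn]Br
F7 | step 4 | 4-[(E)-5-(TBS-oxy)-4-methylpent-3-en-1-yl]furan-2(5H)-one | CC(C)(C)[Si](C)(C)OC/C(C)=C/CCC1=CC(=O)OC1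
F8 | step 4 | (2Z,6E)-8-(TBS-oxy)-3-(hydroxymethyl)-N-methoxy-N,7-dimethylocta-2,6-dienamide | CON(C)C(=O)/C=C(/CC/C=C(\C)CO[Si](C)(C)C(C)(C)C)CO
F9 | step 4 | (2Z,6E)-8-(TBS-oxy)-3-(TBDPS-oxymethyl)-N-methoxy-N,7-dimethylocta-2,6-dienamide | CON(C)C(=O)/C=C(/CC/C=C(\C)CO[Si](C)(C)C(C)(C)C)CO[Si](c1ccccc1)(c1ccccc1)C(C)(C)C
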